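**Retrosynthetic overview**

- The target is the ester of 3-(4-hydroxyphenyl)propanoic acid with an unbranched C25 alcohol. No ring is formed in the route (the benzene ring is bought with the acid) and there is no stereocentre.
- Key disconnection: the C6–C7 bond of the pentacosyl chain, made by crossed Kolbe electrolysis of icosanoic acid with a 7-(acyloxy)heptanoic acid. Two carboxylate-bearing carbons of like polarity are joined as radicals with loss of two CO2.
- Enabling feature: C6 and C7 lie inside an unbroken run of CH2 groups, and the nearest heteroatom (the ester O on C1) is five CH2 groups away from C6. Both partners are therefore plain primary alkyl radicals that neither rearrange nor oxidise on to cations. The benzene ring is kept out of the anodic window by acetylating its C4 oxygen.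
- Second disconnection: the alkyl C1–O bond of the ester, made first by carboxylate alkylation with tert-butyl 7-bromoheptanoate. The tert-butyl ester then unmasks the CO2H for the electrolysis, and the aryl acetate is removed last by aminolysis.

Key step: step 4

Remark: tert-butyl 7-bromoheptanoate, icosanoic acid and 3-(4-hydroxyphenyl)propanoic acid are taken as catalogue compounds. The alkene in fallback compound F2 would be an E/Z mixture and is drawn as E.

**Step 1**
Reactants: 1 3-(4-hydroxyphenyl)propanoic acid; 2 tert-butyl 7-bromoheptanoate
Product: 3 tert-butyl 7-{[3-(4-hydroxyphenyl)propanoyl]oxy}heptanoate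
Conditions: KHCO3 (1.1 equiv), cat. KI, DMF, 45–50 °C
Reagents that add atoms: none
Why: Chemoselective SN2 esterification by carboxylate alkylation, since bicarbonate deprotonates only the carboxylic acid and not the phenol, and the potassium carboxylate displaces the primary bromide in DMF.

**Step 2**
Reactants: 3 tert-butyl 7-{[3-(4-hydroxyphenyl)propanoyl]oxy}heptanoate
Product: 4 tert-butyl 7-{[3-(4-acetoxyphenyl)propanoyl]oxy}heptanoate
Conditions: Ac2O, pyridine, cat. DMAP, CH2Cl2, 0 °C to rt
Reagents that add atoms: acetic anhydride, CC(=O)OC(C)=O
Why: DMAP-catalysed O-acylation of the only free hydroxyl, which turns the easily oxidised phenol into an aryl acetate of roughly alkylbenzene electron density for the anodic step.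

**Step 3**
Reactants: 4 tert-butyl 7-{[3-(4-acetoxyphenyl)propanoyl]oxy}heptanoate
Product: 5 7-{[3-(4-acetoxyphenyl)propanoyl]oxy}heptanoic acid
Conditions: TFA–CH2Cl2 (1:3), 0 °C to rt; toluene co-evaporation
Reagents that add atoms: none
Why: Acidolysis of the tert-butyl ester through the tert-butyl cation (AAL1), a pathway closed to the primary alkyl ester and the aryl acetate, which should both survive.

**Step 4**
Reactants: 5 7-{[3-(4-acetoxyphenyl)propanoyl]oxy}heptanoic acid; 6 icosanoic acid (4 equiv)
Product: 9 pentacosyl 3-(4-acetoxyphenyl)propanoate, via nonadecyl radical 7 (not isolated), via 6-(acyloxy)hexyl radical 8 (not isolated)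
Conditions: Pt anode and Pt cathode, undivided cell, NaOMe (about 10 mol % of total acid), MeOH–light petroleum, 50 °C, constant high current density; stopped while the electrolyte is still faintly acidic, then AcOH quench
Reagents that add atoms: none
Why: Crossed Kolbe electrolysis: both carboxylates are oxidised by one electron at the platinum anode and lose CO2 to give the primary radicals 7 and 8 in the dense adsorbed layer, where they combine to form the C6–C7 bond. The closest known reaction type is the mixed Kolbe coupling of a fatty acid with an ω-acyloxy or half-ester acid, the classical way to extend ester-bearing chains. No ring is closed and no stereocentre is formed. The step needs cross-coupling over homo-coupling, which is statistical and is secured for the valuable partner by the fourfold excess of cheap 6, so that nearly every radical 8 meets a radical 7, while the octatriacontane from 6 is non-polar and should be removed by filtration and chromatography. It also needs the radical and not the cationic (Hofer–Moest) pathway, which follows from both radicals being unstabilised primary alkyls whose nearest heteroatom is five CH2 groups away. Finally the arene must not be oxidised and the esters must not be solvolysed, which the acetylated ring and the acidic carboxylate-buffered electrolyte should secure.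

**Step 5**
Reactants: 9 pentacosyl 3-(4-acetoxyphenyl)propanoate
Product: 10 pentacosyl 3-(4-hydroxyphenyl)propanoate
Conditions: pyrrolidine (3 equiv), THF–CH2Cl2, 0 °C to rt; dilute acid wash, recrystallisation
Reagents that add atoms: none
Why: Chemoselective aminolysis of the aryl acetate, since phenoxide is a far better leaving group than a primary alkoxide, so the amine should cleave only the phenolic ester at room temperature and leave the pentacosyl ester intact.

**Compound list**

1 | 3-(4-hydroxyphenyl)propanoic acid | OC(=O)CCc1ccc(O)cc1 | starting material
2 | tert-butyl 7-bromoheptanoate | CC(C)(C)OC(=O)CCCCCCBr | starting material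
3 | tert-butyl 7-{[3-(4-hydroxyphenyl)propanoyl]oxy}heptanoate | CC(C)(C)OC(=O)CCCCCCOC(=O)CCc1ccc(O)cc1 | intermediate
4 | tert-butyl 7-{[3-(4-acetoxyphenyl)propanoyl]oxy}heptanoate | CC(C)(C)OC(=O)CCCCCCOC(=O)CCc1ccc(OC(C)=O)cc1 | intermediate
5 | 7-{[3-(4-acetoxyphenyl)propanoyl]oxy}heptanoic acid | OC(=O)CCCCCCOC(=O)CCc1ccc(OC(C)=O)cc1 | intermediate
6 | icosanoic acid | CCCCCCCCCCCCCCCCCCCC(=O)O | starting material
7 | nonadecyl radical | CCCCCCCCCCCCCCCCCC[CH2] | intermediate
8 | 6-{[3-(4-acetoxyphenyl)propanoyl]oxy}hexyl radical | [CH2]CCCCCOC(=O)CCc1ccc(OC(C)=O)cc1 | intermediate
9 | pentacosyl 3-(4-acetoxyphenyl)propanoate | CCCCCCCCCCCCCCCCCCCCCCCCCOC(=O)CCc1ccc(OC(C)=O)cc1 | intermediate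
10 | pentacosyl 3-(4-hydroxyphenyl)propanoate | CCCCCCCCCCCCCCCCCCCCCCCCCOC(=O)CCc1ccc(O)cc1 | target

**Step count and risks**

Total step count: 5. Longest linear sequence: 5 steps (1 → 3 → 4 → 5 → 9 → 10); icosanoic acid 6 enters at step 4.

Steps most likely to fail:

1. Step 4 (crossed Kolbe electrolysis). The radical combination is statistical, so much of the current goes into homo-coupling. The waxy products may passivate the anode. The arene may be oxidised, or the aryl acetate solvolysed in the alkaline cathode layer. Fallback, from 1 and returning at 10: the same C6–C7 bond is made at the alkene oxidation level by olefin metathesis, with the phenol left free. Fischer esterification of 1 with hept-6-en-1-ol (C=CCCCCCO; cat. p-TsOH, toluene, Dean–Stark) should give hept-6-en-1-yl 3-(4-hydroxyphenyl)propanoate F1. Cross-metathesis of F1 with excess icos-1-ene (C=CCCCCCCCCCCCCCCCCCC; second-generation Ru carbene catalyst, CH2Cl2, 40 °C, ethene swept out) should give pentacos-6-en-1-yl 3-(4-hydroxyphenyl)propanoate F2 as an E/Z mixture. Hydrogenation (H2, Pd/C, EtOAc) should then give 10 directly.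

2. Step 1 (carboxylate alkylation beside a free phenol). Chemoselectivity may be lost through competing O-alkylation of the phenol, or the bromide may be consumed by elimination in warm DMF. Fallback, from 1 and returning at 4: the order of events is inverted so that no selectivity is needed. Acetylation of 1 (Ac2O, pyridine, rt, then aqueous work-up to hydrolyse the mixed anhydride) should give 3-(4-acetoxyphenyl)propanoic acid F3. Its caesium carboxylate (Cs2CO3, 0.55 equiv, DMF, rt) should then be alkylated by 2 to give 4, so that steps 1 and 2 are replaced.

3. Step 5 (selective deacetylation). The waxy substrate may dissolve poorly and react incompletely, or forcing the reaction may bring on aminolysis of the pentacosyl ester. Fallback, from 9 and returning at 10: selectivity is given up and the ester is rebuilt. Exhaustive saponification of 9 (KOH, EtOH–THF–H2O, reflux, then acidification) should give pentacosan-1-ol F4, which is separated by extraction from the water-soluble acids. Fischer esterification of F4 with 1 (cat. p-TsOH, toluene, Dean–Stark), under which the phenol is not acylated, should give 10.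

**Further compounds**

F1 | step 4 | hept-6-en-1-yl 3-(4-hydroxyphenyl)propanoate | C=CCCCCCOC(=O)CCc1ccc(O)cc1
F2 | step 4 | (E)-pentacos-6-en-1-yl 3-(4-hydroxyphenyl)propanoate (E/Z mixture, E drawn) | CCCCCCCCCCCCCCCCCC/C=C/CCCCCOC(=O)CCc1ccc(O)cc1
F3 | step 1 | 3-(4-acetoxyphenyl)propanoic acid | CC(=O)Oc1ccc(CCC(=O)O)cc1
F4 | step 5 | pentacosan-1-ol | CCCCCCCCCCCCCCCCCCCCCCCCCO
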